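5-Methoxyresorcinol (ring A) and 2,4-dihydroxyphenylacetic acid (ring B) are joined through an aryne/DMF/enolate annulation that builds the pyranone.

- The target is 3-(2,4-dihydroxyphenyl)-5-hydroxy-7-methoxy-6-(3-methylbut-2-enyl)coumarin. The retrosynthesis first cuts the C6–prenyl bond (back to an O5 1,1-dimethylallyl ether, Claisen), then all four pyranone bonds O1–C8a, C4–C4a, C3–C4 and O1–C2.
- Enabling feature: O1 and C4 sit on the neighbouring ring-A carbons C8a and C4a, right beside the C5 oxygen. A 3-alkoxyaryne takes a nucleophile at its distal carbon (C8a) and an electrophile at its proximal carbon (C4a), which is this pattern.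
- Ring A is bought as 5-methoxyresorcinol and converted into a 3-alkoxy-2-silylaryl triflate (steps 1–5). Ring B is bought as 2,4-dihydroxyphenylacetic acid and protected (steps 6–7).
- The pyranone is the only ring made. It forms in step 8 from the aryne, DMF (supplies O1 and C4) and the arylacetate enolate (supplies C3 and C2).
- Endgame (steps 9–13): O5 unmasking, O-dimethylpropargylation, semi-hydrogenation, Claisen shift to C6, MOM removal.
- Stereochemistry: none to set.

Key step: step 8

Remark: the target has no stereocentre and no stereogenic double bond (the prenyl alkene carries two identical methyl groups), so "single enantiomer" is read as the one achiral compound drawn.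

Step 1
Reactants: 1 5-methoxyresorcinol (5-methoxybenzene-1,3-diol)
Product: 2 5-methoxy-1,3-phenylene bis(N,N-diethylcarbamate)
Conditions: Et2NCOCl (2.4 equiv), K2CO3, MeCN, reflux
Reagents that add atoms: N,N-diethylcarbamoyl chloride, CCN(CC)C(=O)Cl
Why: O-carbamoylation of both phenols (nucleophilic acyl substitution) should be clean and installs two identical, strong directing groups while keeping the molecule symmetric.

Step 2
Reactants: 2 5-methoxy-1,3-phenylene bis(N,N-diethylcarbamate)
Product: 4 5-methoxy-2-(trimethylsilyl)-1,3-phenylene bis(N,N-diethylcarbamate), via 2-lithio bis-carbamate 3 (not isolated)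
Conditions: s-BuLi, TMEDA, THF, −78 °C; then Me3SiCl, −78 °C → rt
Reagents that add atoms: chlorotrimethylsilane, C[Si](C)(C)Cl
Why: Directed ortho-metalation should take place at C2, the only C–H flanked by two O-carbamates (stronger directors than OMe), and the silyl quench at −78 °C precedes any anionic ortho-Fries shift.

Step 3
Reactants: 4 5-methoxy-2-(trimethylsilyl)-1,3-phenylene bis(N,N-diethylcarbamate)
Product: 5 5-methoxy-2-(trimethylsilyl)benzene-1,3-diol
Conditions: LiAlH4, THF, 0 °C → rt; aq. Rochelle salt work-up (pH ≥ 7); used crude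
Reagents that add atoms: none
Why: Reductive cleavage of aryl carbamates by hydride attack at the carbamoyl carbon should free both phenols while the aryl–silicon bond is inert to hydride, and the non-acidic work-up avoids ipso-protodesilylation.

Step 4
Reactants: 5 5-methoxy-2-(trimethylsilyl)benzene-1,3-diol
Product: 6 5-methoxy-3-[(4-methoxybenzyl)oxy]-2-(trimethylsilyl)phenol
Conditions: PMBCl (1.0 equiv), K2CO3 (1.0 equiv), NaI (cat.), acetone, 40 °C
Reagents that add atoms: 4-methoxybenzyl chloride, COc1ccc(CCl)cc1
Why: Williamson etherification of the symmetric diol gives the same mono-ether whichever hydroxyl reacts, so only mono- versus bis-alkylation has to be held back by the stoichiometry, and diol and bis-ether should be separable.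

Step 5
Reactants: 6 5-methoxy-3-[(4-methoxybenzyl)oxy]-2-(trimethylsilyl)phenol
Product: 7 5-methoxy-3-[(4-methoxybenzyl)oxy]-2-(trimethylsilyl)phenyl trifluoromethanesulfonate
Conditions: PhNTf2, DBU, MeCN, rt
Reagents that add atoms: N-phenylbis(trifluoromethanesulfonimide), O=S(=O)(N(c1ccccc1)S(=O)(=O)C(F)(F)F)C(F)(F)F
Why: O-sulfonylation of the hindered phenoxide with the mild triflyl donor PhNTf2 is the standard last step towards ortho-silylaryl triflates and should tolerate the PMB ether and the electron-rich arylsilane.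

Step 6
Reactants: 8 2,4-dihydroxyphenylacetic acid
Product: 9 methyl 2-(2,4-dihydroxyphenyl)acetate
Conditions: MeOH, H2SO4 (cat.), reflux
Reagents that add atoms: methanol, CO
Why: Fischer esterification in excess methanol should drive the equilibrium to the ester, any benzofuranone formed by lactonisation being reopened by methanolysis.

Step 7
Reactants: 9 methyl 2-(2,4-dihydroxyphenyl)acetate
Product: 10 methyl 2-[2,4-bis(methoxymethoxy)phenyl]acetate
Conditions: MOMCl, i-Pr2NEt, CH2Cl2, 0 °C → rt
Reagents that add atoms: chloromethyl methyl ether, COCCl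
Why: O-alkylation of both phenols with the α-chloro ether under amine base (MOM ether formation) should give acetals that survive amide base, fluoride, DDQ and heat and that leave the ester α-CH2 untouched.

Step 8
Reactants: 7 5-methoxy-3-[(4-methoxybenzyl)oxy]-2-(trimethylsilyl)phenyl trifluoromethanesulfonate, 10 methyl 2-[2,4-bis(methoxymethoxy)phenyl]acetate, 11 N,N-dimethylformamide
Product: 17 3-[2,4-bis(methoxymethoxy)phenyl]-7-methoxy-5-[(4-methoxybenzyl)oxy]-2H-chromen-2-one, via chlorozinc enolate 12 (not isolated), via aryne 13 (not isolated), via aminobenzoxete 14 (not isolated), via aminoquinone methide 15 (not isolated), via 4-aminodihydrocoumarin 16 (not isolated)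
Conditions: 10, LiHMDS, THF, −78 °C; ZnCl2, −78 → 0 °C; then 7, anhydrous CsF, DMF (solvent and reactant), rt
Reagents that add atoms: none
Why: Fluoride-induced 1,2-elimination of 7 should give the 3-alkoxyaryne 13, whose distal carbon (future C8a) is attacked by the formamide oxygen while the proximal carbon (future C4a) closes onto the iminium carbon, so that formal [2+2] insertion into the C=O bond gives benzoxete 14 and its 4π ring opening gives aminoquinone methide 15. Zinc enolate 12 then adds to the iminium carbon of 15 (C3–C4, Mannich-type), the phenoxide O1 attacks the methyl ester (6-exo-trig acyl substitution, O1–C2) to give lactone 16, and E1cB loss of dimethylamine installs the C3=C4 double bond of 17. The closest known reaction type is the fluoride-promoted three-component coupling of arynes, DMF and active methylene compounds or ester enolates to coumarins, a formal [4+2] annulation of the ortho-quinone methide. The pyranone, the only ring formed, closes stepwise with the C–C bond first and the lactone second, and no stereocentre remains in 17. The selectivity needed is the orientation of DMF addition, which the inductively withdrawing C5 alkoxy group secures by distorting the aryne so that the nucleophile attacks the carbon meta to it. Using DMF as solvent should make carbonyl insertion outrun direct arylation of the enolate.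

Step 9
Reactants: 17 3-[2,4-bis(methoxymethoxy)phenyl]-7-methoxy-5-[(4-methoxybenzyl)oxy]-2H-chromen-2-one
Product: 18 3-[2,4-bis(methoxymethoxy)phenyl]-5-hydroxy-7-methoxy-2H-chromen-2-one
Conditions: DDQ, CH2Cl2/pH 7 buffer, 0 °C → rt
Reagents that add atoms: none
Why: Oxidative cleavage of the 4-methoxybenzyl ether by DDQ (benzylic oxidation, then hydrolysis) should free O5 selectively, since MOM acetals, the aryl methyl ether and the lactone are not oxidised under buffered conditions.

Step 10
Reactants: 18 3-[2,4-bis(methoxymethoxy)phenyl]-5-hydroxy-7-methoxy-2H-chromen-2-one, 19 3-chloro-3-methylbut-1-yne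
Product: 20 3-[2,4-bis(methoxymethoxy)phenyl]-7-methoxy-5-[(2-methylbut-3-yn-2-yl)oxy]-2H-chromen-2-one
Conditions: CuCl2·2H2O (cat.), DBU, MeCN, 0 °C
Reagents that add atoms: none
Why: Copper-catalysed propargylic substitution of the tertiary chloride by a phenoxide is the established route to aryl 1,1-dimethylpropargyl ethers, and O5 is the only free hydroxyl.

Step 11
Reactants: 20 3-[2,4-bis(methoxymethoxy)phenyl]-7-methoxy-5-[(2-methylbut-3-yn-2-yl)oxy]-2H-chromen-2-one
Product: 21 3-[2,4-bis(methoxymethoxy)phenyl]-7-methoxy-5-[(2-methylbut-3-en-2-yl)oxy]-2H-chromen-2-one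
Conditions: H2 (1 atm), Lindlar catalyst, quinoline, EtOAc, rt
Reagents that add atoms: none
Why: Lindlar semi-hydrogenation should stop at the terminal alkene when hydrogen uptake is monitored, and the conjugated trisubstituted C3=C4 bond of the coumarin is not reduced over the poisoned catalyst.

Step 12
Reactants: 21 3-[2,4-bis(methoxymethoxy)phenyl]-7-methoxy-5-[(2-methylbut-3-en-2-yl)oxy]-2H-chromen-2-one
Product: 23 3-[2,4-bis(methoxymethoxy)phenyl]-5-hydroxy-7-methoxy-6-(3-methylbut-2-en-1-yl)-2H-chromen-2-one, via C6 dienone 22 (not isolated)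
Conditions: PhNEt2, 130 °C
Reagents that add atoms: none
Why: The aromatic Claisen [3,3]-rearrangement of the 1,1-dimethylallyl ether should deliver the allyl unit with inversion, as a prenyl group, to C6, the only ortho carbon bearing hydrogen (C4a is the ring fusion), and dienone 22 tautomerises to the phenol.

Step 13
Reactants: 23 3-[2,4-bis(methoxymethoxy)phenyl]-5-hydroxy-7-methoxy-6-(3-methylbut-2-en-1-yl)-2H-chromen-2-one
Product: 24 3-(2,4-dihydroxyphenyl)-5-hydroxy-7-methoxy-6-(3-methylbut-2-en-1-yl)-2H-chromen-2-one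
Conditions: conc. HCl (few equiv), MeOH, rt
Reagents that add atoms: none
Why: Acid-catalysed methanolysis of the two MOM acetals should free the resorcinol hydroxyls, and brief treatment at room temperature is chosen to leave the prenyl alkene next to the free C5 hydroxyl uncyclised.

Compound list
1 | 5-methoxyresorcinol (5-methoxybenzene-1,3-diol) | COc1cc(O)cc(O)c1 | starting material
2 | 5-methoxy-1,3-phenylene bis(N,N-diethylcarbamate) | CCN(CC)C(=O)Oc1cc(OC)cc(OC(=O)N(CC)CC)c1 | intermediate
3 | 2-lithio-5-methoxy-1,3-phenylene bis(N,N-diethylcarbamate) | [Li]c1c(OC(=O)N(CC)CC)cc(OC)cc1OC(=O)N(CC)CC | intermediate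
4 | 5-methoxy-2-(trimethylsilyl)-1,3-phenylene bis(N,N-diethylcarbamate) | CCN(CC)C(=O)Oc1cc(OC)cc(OC(=O)N(CC)CC)c1[Si](C)(C)C | intermediate
5 | 5-methoxy-2-(trimethylsilyl)benzene-1,3-diol | COc1cc(O)c([Si](C)(C)C)c(O)c1 | intermediate
6 | 5-methoxy-3-[(4-methoxybenzyl)oxy]-2-(trimethylsilyl)phenol | COc1ccc(COc2cc(OC)cc(O)c2[Si](C)(C)C)cc1 | intermediate
7 | 5-methoxy-3-[(4-methoxybenzyl)oxy]-2-(trimethylsilyl)phenyl trifluoromethanesulfonate | COc1cc(OCc2ccc(OC)cc2)c([Si](C)(C)C)c(OS(=O)(=O)C(F)(F)F)c1 | intermediate
8 | 2,4-dihydroxyphenylacetic acid | OC(=O)Cc1ccc(O)cc1O | starting material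
9 | methyl 2-(2,4-dihydroxyphenyl)acetate | COC(=O)Cc1ccc(O)cc1O | intermediate
10 | methyl 2-[2,4-bis(methoxymethoxy)phenyl]acetate | COCOc1ccc(CC(=O)OC)c(OCOC)c1 | intermediate
11 | N,N-dimethylformamide | CN(C)C=O | starting material
12 | chlorozinc enolate of 10, chloro{[2-(2,4-bis(methoxymethoxy)phenyl)-1-methoxyethenyl]oxy}zinc (enolate geometry not defined) | COCOc1ccc(C=C(OC)O[Zn]Cl)c(OCOC)c1 | intermediate
13 | 5-methoxy-3-[(4-methoxybenzyl)oxy]benzyne (1,2-didehydrobenzene) | COC1=CC#CC(OCc2ccc(OC)cc2)=C1 | intermediate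
14 | 5-methoxy-3-[(4-methoxybenzyl)oxy]-N,N-dimethyl-2H-benzo[b]oxet-2-amine (racemic) | CN(C)C1Oc2cc(OC)cc(OCc3ccc(OC)cc3)c21 | intermediate
15 | 6-[(dimethylamino)methylidene]-3-methoxy-5-[(4-methoxybenzyl)oxy]cyclohexa-2,4-dien-1-one | CN(C)C=C1C(=O)C=C(OC)C=C1OCc1ccc(OC)cc1 | intermediate
16 | 3-[2,4-bis(methoxymethoxy)phenyl]-4-(dimethylamino)-7-methoxy-5-[(4-methoxybenzyl)oxy]chroman-2-one (racemic diastereomer mixture) | CN(C)C1C(c2ccc(OCOC)cc2OCOC)C(=O)Oc2cc(OC)cc(OCc3ccc(OC)cc3)c21 | intermediate
17 | 3-[2,4-bis(methoxymethoxy)phenyl]-7-methoxy-5-[(4-methoxybenzyl)oxy]-2H-chromen-2-one | COCOc1ccc(-c2cc3c(OCc4ccc(OC)cc4)cc(OC)cc3oc2=O)c(OCOC)c1 | intermediate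
18 | 3-[2,4-bis(methoxymethoxy)phenyl]-5-hydroxy-7-methoxy-2H-chromen-2-one | COCOc1ccc(-c2cc3c(O)cc(OC)cc3oc2=O)c(OCOC)c1 | intermediate
19 | 3-chloro-3-methylbut-1-yne | CC(C)(Cl)C#C | starting material
20 | 3-[2,4-bis(methoxymethoxy)phenyl]-7-methoxy-5-[(2-methylbut-3-yn-2-yl)oxy]-2H-chromen-2-one | COCOc1ccc(-c2cc3c(OC(C)(C)C#C)cc(OC)cc3oc2=O)c(OCOC)c1 | intermediate
21 | 3-[2,4-bis(methoxymethoxy)phenyl]-7-methoxy-5-[(2-methylbut-3-en-2-yl)oxy]-2H-chromen-2-one | COCOc1ccc(-c2cc3c(OC(C)(C)C=C)cc(OC)cc3oc2=O)c(OCOC)c1 | intermediate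
22 | 3-[2,4-bis(methoxymethoxy)phenyl]-7-methoxy-6-(3-methylbut-2-en-1-yl)-6H-chromene-2,5-dione (racemic) | COCOc1ccc(C2=CC3=C(OC2=O)C=C(OC)C(CC=C(C)C)C3=O)c(OCOC)c1 | intermediate
23 | 3-[2,4-bis(methoxymethoxy)phenyl]-5-hydroxy-7-methoxy-6-(3-methylbut-2-en-1-yl)-2H-chromen-2-one | COCOc1ccc(-c2cc3c(O)c(CC=C(C)C)c(OC)cc3oc2=O)c(OCOC)c1 | intermediate
24 | 3-(2,4-dihydroxyphenyl)-5-hydroxy-7-methoxy-6-(3-methylbut-2-en-1-yl)-2H-chromen-2-one (achiral) | COc1cc2oc(=O)c(-c3ccc(O)cc3O)cc2c(O)c1CC=C(C)C | target

Total step count: 13. Longest linear sequence: 11 steps (steps 1–5, then 8–13, from 5-methoxyresorcinol); steps 6–7 form the short branch.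

Steps most likely to fail

Step 8. The three components may fail to converge. The enolate may be protonated by moisture from the fluoride source, it may add directly to the aryne, or the hindered, electron-rich aminoquinone methide may be captured too slowly and be lost on work-up. The fallback separates the aryne/DMF insertion from the ring closure. Setting out from 7 and 11, CsF in DMF containing water should hydrolyse the aryne/DMF adduct to 2-hydroxy-4-methoxy-6-[(4-methoxybenzyl)oxy]benzaldehyde F1. Ester 10 is saponified (LiOH, THF/H2O) to 2-[2,4-bis(methoxymethoxy)phenyl]acetic acid F2. A Perkin–Oglialoro condensation of the two (Ac2O, Et3N, 110 °C) then forms C3–C4 and O1–C2 and comes back to the route at 17.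

Step 4. The very electron-rich silyl diol may undergo ipso-protodesilylation during work-up or alkylation, and mono-etherification may run on to the bis-ether. The fallback carries bromine instead of silicon through deprotection and desymmetrisation and brings in silicon last. Setting out from 2, lithiation as in step 2 (aryllithium 3) and quench with BrCCl2CCl2Br should give 2-bromo-5-methoxy-1,3-phenylene bis(N,N-diethylcarbamate) F3. Hydrolysis (KOH, EtOH, reflux) gives the robust 2-bromo-5-methoxybenzene-1,3-diol F4. Mono-alkylation (PMBCl, K2CO3, acetone) gives 2-bromo-5-methoxy-3-[(4-methoxybenzyl)oxy]phenol F5, and hexamethyldisilazane converts it into its trimethylsilyl ether {2-bromo-5-methoxy-3-[(4-methoxybenzyl)oxy]phenoxy}trimethylsilane F6. n-BuLi (THF, −78 °C → rt) then effects bromine–lithium exchange and the retro-Brook O→C silyl shift, and aqueous work-up comes back to the route at 6.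

Step 13. The acid may protonate the prenyl alkene, so that the free C5 hydroxyl closes onto it (chroman formation) or methanol or HCl adds across it. The fallback unmasks ring B before any prenyl group exists. Setting out from 20, HCl/MeOH at rt should remove both MOM groups at the stage of the tertiary propargylic ether, which ionises far less readily than an allylic ether. This gives 3-(2,4-dihydroxyphenyl)-7-methoxy-5-[(2-methylbut-3-yn-2-yl)oxy]-2H-chromen-2-one F7. Lindlar semi-hydrogenation gives 3-(2,4-dihydroxyphenyl)-7-methoxy-5-[(2-methylbut-3-en-2-yl)oxy]-2H-chromen-2-one F8. The Claisen rearrangement (PhNEt2, 130 °C) then comes back to the route at 24, with no acid treatment after the prenyl group is in place.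

Further compounds
F1 | step 8 | 2-hydroxy-4-methoxy-6-[(4-methoxybenzyl)oxy]benzaldehyde | COc1ccc(COc2cc(OC)cc(O)c2C=O)cc1
F2 | step 8 | 2-[2,4-bis(methoxymethoxy)phenyl]acetic acid | COCOc1ccc(CC(=O)O)c(OCOC)c1
F3 | step 4 | 2-bromo-5-methoxy-1,3-phenylene bis(N,N-diethylcarbamate) | COc1cc(OC(=O)N(CC)CC)c(Br)c(OC(=O)N(CC)CC)c1
F4 | step 4 | 2-bromo-5-methoxybenzene-1,3-diol | COc1cc(O)c(Br)c(O)c1
F5 | step 4 | 2-bromo-5-methoxy-3-[(4-methoxybenzyl)oxy]phenol | COc1ccc(COc2cc(OC)cc(O)c2Br)cc1
F6 | step 4 | {2-bromo-5-methoxy-3-[(4-methoxybenzyl)oxy]phenoxy}trimethylsilane | COc1ccc(COc2cc(OC)cc(O[Si](C)(C)C)c2Br)cc1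
F7 | step 13 | 3-(2,4-dihydroxyphenyl)-7-methoxy-5-[(2-methylbut-3-yn-2-yl)oxy]-2H-chromen-2-one | COc1cc(OC(C)(C)C#C)c2cc(-c3ccc(O)cc3O)c(=O)oc2c1
F8 | step 13 | 3-(2,4-dihydroxyphenyl)-7-methoxy-5-[(2-methylbut-3-en-2-yl)oxy]-2H-chromen-2-one | COc1cc(OC(C)(C)C=C)c2cc(-c3ccc(O)cc3O)c(=O)oc2c1
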